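**Plan**

- Retrosynthesis: the three ester C–O bonds are cut first (O5–Bz, O7–Bz, O3–Ac), then the C4–O and C5–O bonds (alkene dihydroxylation), then the C1=C2 alkene (loss of HBr from an α-bromo aldehyde), and last the ring bonds C2–C3 and C1–C6 in a [4+2] sense.
- Enabling feature: in the ring C1(C7)=C2–C3(O)–C4(O)–C5(O)–C6(O) the cis oxygens on C3 and C6 flank a C4–C5 unit that can be an alkene. This is the imprint of an (E,E)-1,4-dioxygenated butadiene (C3–C6) joined to a two-carbon dienophile (C1–C2) that carries C7.
- Forward: the only ring is closed in step 2 from 2-bromoacrolein and (1E,3E)-1,4-diacetoxybutadiene. Osmylation, acetonide protection, HBr loss, carbonyl reduction and ester adjustment follow.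
- Stereochemistry: C3/C6 cis from the diene geometry, absolute sense from a chiral oxazaborolidinium catalyst combined with endo addition, C4/C5 from osmylation anti to both acetoxy groups. C1 is a temporary centre.
- Differentiation: O6/O7 are masked together as a cyclic boronate so that only O3 is acetylated. O5 is distinguished from O4 by opening of a cyclic orthobenzoate to the axial ester.

Key step: step 2

Remark on numbering: in all names the locants C1–C7 are those of the target skeleton (C1 carries C7, C2 is the vinylic CH, C3–C6 follow round the ring), also where a systematic name would number differently.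

Assumption: the cycloaddition is taken to follow the endo mode (formyl group under the diene) usual for acyclic (E,E)-dienes, so that in 5 the formyl group is cis and the bromine trans to both acetoxy groups; this centre is erased in step 5.

**Route**

Step 1
Reactants: 1 acrolein
Product: 3 2-bromoacrolein, via 2,3-dibromopropanal 2 (not isolated)
Conditions: Br2, CH2Cl2, −78 °C; then Et3N, −78 → 0 °C; distilled and used fresh
Reagents that add atoms: bromine, BrBr
Why: Bromine adds across the enal double bond and triethylamine then removes the acidic α-hydrogen with loss of the β-bromide (bromination–dehydrobromination), a standard route to α-bromo enals.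

Step 2
Reactants: 3 2-bromoacrolein; 4 (1E,3E)-1,4-diacetoxybuta-1,3-diene
Product: 5 (1R,3R,6R)-3,6-diacetoxy-1-bromocyclohex-4-ene-1-carbaldehyde (acetoxy groups cis to each other and to CHO, Br trans)
Conditions: (S)-3,3-diphenyl-1-(o-tolyl)tetrahydropyrrolo[1,2-c][1,3,2]oxazaborolidinium bis(trifluoromethanesulfonyl)imide (15 mol %, made from the neutral oxazaborolidine and HNTf2), CH2Cl2, −78 → −40 °C
Reagents that add atoms: none
Why: The N-protonated oxazaborolidine binds the formyl oxygen of 3 (with a formyl C–H···O contact to the ring oxygen) and lowers its LUMO, so that the diene adds in a concerted, asynchronous, suprafacial [4+2] process in which the C2–C3 bond is more advanced than C1–C6. The closest known reaction type is the oxazaborolidinium-catalysed enantioselective Diels–Alder reaction of 2-bromoacrolein with simple dienes, and thermal cycloadditions of 4 with acrylic dienophiles indicate that this diene is competent. The six-membered carbocycle is closed by intermolecular [4+2] cycloaddition, both new σ-bonds forming in the same event. C3 and C6 come out cis because both acetoxy groups sit on the outside of the s-cis (E,E)-diene; C1 is fixed relative to them by the endo placement of the boron-bound formyl group; the absolute sense comes from the catalyst, whose nearby phenyl group covers one face of the s-trans enal, so that the (S)-catalyst should give the (1R) adduct. The step needs enantioface and endo control but no regiocontrol, because 4 is constitutionally symmetric. Since step 5 erases C1, any exo adduct would later converge on the mirror-image series and is therefore removed as a diastereomer at the stage of 5, 6 or 7.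

Step 3
Reactants: 5 (1R,3R,6R)-3,6-diacetoxy-1-bromocyclohex-4-ene-1-carbaldehyde
Product: 6 (1R,3R,4R,5S,6R)-3,6-diacetoxy-1-bromo-4,5-dihydroxycyclohexane-1-carbaldehyde
Conditions: OsO4 (3 mol %), NMO, acetone–H2O, 0 °C → rt; Na2SO3 quench
Reagents that add atoms: osmium tetroxide, O=[Os](=O)(=O)=O (transfers both oxygens and is regenerated); N-methylmorpholine N-oxide, C[N+]1([O-])CCOCC1; water, O
Why: Upjohn dihydroxylation, in which OsO4 adds suprafacially to the C4=C5 alkene from the face opposite to the two allylic acetoxy groups, sets C4 and C5 cis to each other and trans to O3 and O6.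

Step 4
Reactants: 6 (1R,3R,4R,5S,6R)-3,6-diacetoxy-1-bromo-4,5-dihydroxycyclohexane-1-carbaldehyde
Product: 7 (1R,3R,4S,5S,6R)-3,6-diacetoxy-1-bromo-4,5-(isopropylidenedioxy)cyclohexane-1-carbaldehyde
Conditions: 2-methoxypropene, PPTS (cat.), CH2Cl2, 0 °C → rt
Reagents that add atoms: 2-methoxypropene, COC(C)=C
Why: Kinetic acetalisation of the cis-4,5-diol with an enol ether gives the cis-fused dioxolane under mildly acidic, nearly methanol-free conditions that leave the hindered α-bromo aldehyde and the acetates untouched.

Step 5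
Reactants: 7 (1R,3R,4S,5S,6R)-3,6-diacetoxy-1-bromo-4,5-(isopropylidenedioxy)cyclohexane-1-carbaldehyde
Product: 8 (3R,4S,5R,6S)-3,6-diacetoxy-4,5-(isopropylidenedioxy)cyclohex-1-ene-1-carbaldehyde
Conditions: DBU (1.2 equiv), CH2Cl2, 0 °C, short reaction time
Reagents that add atoms: none
Why: E2 dehydrobromination, in which the C1 bromine is cis to H6 and can be anti-periplanar only to a hydrogen on C2, should give the conjugated C1=C2 enal regioselectively while removing the temporary C1 stereocentre.

Step 6
Reactants: 8 (3R,4S,5R,6S)-3,6-diacetoxy-4,5-(isopropylidenedioxy)cyclohex-1-ene-1-carbaldehyde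
Product: 10 (3R,4S,5R,6S)-1-(hydroxymethyl)-4,5-(isopropylidenedioxy)cyclohex-1-ene-3,6-diol, via diacetoxy allylic alcohol 9 (not isolated)
Conditions: NaBH4, CeCl3·7H2O, MeOH, −78 °C; then K2CO3 (cat.), rt
Reagents that add atoms: none
Why: Luche 1,2-reduction (NaBH4 with CeCl3) reduces the enal carbonyl without conjugate addition, and carbonate-catalysed methanolysis in the same pot then cleaves both acetates without touching the acetonide or any stereocentre.

Step 7
Reactants: 10 (3R,4S,5R,6S)-1-(hydroxymethyl)-4,5-(isopropylidenedioxy)cyclohex-1-ene-3,6-diol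
Product: 13 (3R,4S,5R,6S)-3-acetoxy-1-(hydroxymethyl)-4,5-(isopropylidenedioxy)cyclohex-1-en-6-ol, via 6,7-O-phenylboronate 11 (not isolated), via 3-O-acetyl 6,7-O-phenylboronate 12 (not isolated)
Conditions: PhB(OH)2 (1.05 equiv), 4 Å MS, CH2Cl2, rt; then Ac2O, pyridine, DMAP (cat.), 0 °C → rt; then pinacol, THF–H2O, rt
Reagents that add atoms: acetic anhydride, CC(=O)OC(C)=O; phenylboronic acid, OB(O)c1ccccc1 (its boron and phenyl are present only in 11 and 12)
Why: Temporary boronate protection followed by esterification, in which phenylboronic acid condenses with the 1,3-related O6/O7 pair to a six-membered cyclic boronate (O3 has no free partner because O4 is in the acetonide), allows acetylation only at O3 before transesterification with pinacol releases the 6,7-diol.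

Step 8
Reactants: 13 (3R,4S,5R,6S)-3-acetoxy-1-(hydroxymethyl)-4,5-(isopropylidenedioxy)cyclohex-1-en-6-ol; 14 benzoyl chloride
Product: 15 [(3R,4S,5R,6S)-3-acetoxy-6-hydroxy-4,5-(isopropylidenedioxy)cyclohex-1-en-1-yl]methyl benzoate
Conditions: BzCl (1.05 equiv), 2,4,6-collidine, CH2Cl2, −40 → −10 °C
Reagents that add atoms: none
Why: Kinetically selective acylation, in which the primary allylic C7 hydroxyl reacts with one equivalent of acid chloride at low temperature much faster than the secondary C6 hydroxyl flanked by C1 and the acetonide-bearing C5.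

Step 9
Reactants: 15 [(3R,4S,5R,6S)-3-acetoxy-6-hydroxy-4,5-(isopropylidenedioxy)cyclohex-1-en-1-yl]methyl benzoate
Product: 16 [(3R,4R,5R,6S)-3-acetoxy-4,5,6-trihydroxycyclohex-1-en-1-yl]methyl benzoate
Conditions: TFA–H2O (9:1), CH2Cl2, 0 °C
Reagents that add atoms: none
Why: Acid-catalysed hydrolysis of the isopropylidene acetal frees the cis-4,5-diol, while the acidic medium leaves the acetate and benzoate in place and disfavours acyl migration.

Step 10
Reactants: 16 [(3R,4R,5R,6S)-3-acetoxy-4,5,6-trihydroxycyclohex-1-en-1-yl]methyl benzoate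
Product: 18 [(3R,4S,5R,6S)-3-acetoxy-5-(benzoyloxy)-4,6-dihydroxycyclohex-1-en-1-yl]methyl benzoate (CNP0169028.1), via 4,5-orthobenzoate 17 (not isolated)
Conditions: PhC(OMe)3 (1.5 equiv), CSA (cat.), MeCN, rt; then 80 % aq. AcOH, 0 °C → rt
Reagents that add atoms: trimethyl orthobenzoate, COC(OC)(OC)c1ccccc1; water, O
Why: Orthoester monoacylation, in which the cyclic orthoester forms only on the cis-4,5-diol and is opened by mild aqueous acid through the dioxolan-2-ylium ion and hemiorthoester to the axial ester, should place the benzoate on C5 and leave O4 free, because in the preferred half-chair O6 is pseudoaxial (avoiding allylic strain with C7) and O5 is therefore axial.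

**Compound list**

1 | acrolein (prop-2-enal) | C=CC=O | starting material
2 | 2,3-dibromopropanal (racemic, formed in situ) | O=CC(Br)CBr | intermediate
3 | 2-bromoacrolein (2-bromoprop-2-enal) | C=C(Br)C=O | intermediate
4 | (1E,3E)-1,4-diacetoxybuta-1,3-diene | CC(=O)O/C=C/C=C/OC(C)=O | starting material
5 | (1R,3R,6R)-3,6-diacetoxy-1-bromocyclohex-4-ene-1-carbaldehyde | CC(=O)O[C@@H]1C[C@](Br)(C=O)[C@H](OC(C)=O)C=C1 | intermediate
6 | (1R,3R,4R,5S,6R)-3,6-diacetoxy-1-bromo-4,5-dihydroxycyclohexane-1-carbaldehyde | CC(=O)O[C@@H]1C[C@](Br)(C=O)[C@H](OC(C)=O)[C@@H](O)[C@H]1O | intermediate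
7 | (1R,3R,4S,5S,6R)-3,6-diacetoxy-1-bromo-4,5-(isopropylidenedioxy)cyclohexane-1-carbaldehyde | CC(=O)O[C@@H]1C[C@](Br)(C=O)[C@H](OC(C)=O)[C@H]2OC(C)(C)O[C@@H]12 | intermediate
8 | (3R,4S,5R,6S)-3,6-diacetoxy-4,5-(isopropylidenedioxy)cyclohex-1-ene-1-carbaldehyde | CC(=O)O[C@@H]1C=C(C=O)[C@H](OC(C)=O)[C@H]2OC(C)(C)O[C@@H]12 | intermediate
9 | [(3R,4S,5R,6S)-3,6-diacetoxy-4,5-(isopropylidenedioxy)cyclohex-1-en-1-yl]methanol (formed in situ) | CC(=O)O[C@@H]1C=C(CO)[C@H](OC(C)=O)[C@H]2OC(C)(C)O[C@@H]12 | intermediate
10 | (3R,4S,5R,6S)-1-(hydroxymethyl)-4,5-(isopropylidenedioxy)cyclohex-1-ene-3,6-diol | O[C@@H]1C=C(CO)[C@H](O)[C@H]2OC(C)(C)O[C@@H]12 | intermediate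
11 | cyclic 6,7-O-phenylboronate of 10, C3 hydroxyl free (formed in situ) | O[C@@H]1C=C2COB(c3ccccc3)O[C@@H]2[C@H]3OC(C)(C)O[C@@H]13 | intermediate
12 | 3-O-acetyl derivative of 11 (formed in situ) | CC(=O)O[C@@H]1C=C2COB(c3ccccc3)O[C@@H]2[C@H]3OC(C)(C)O[C@@H]13 | intermediate
13 | (3R,4S,5R,6S)-3-acetoxy-1-(hydroxymethyl)-4,5-(isopropylidenedioxy)cyclohex-1-en-6-ol | CC(=O)O[C@@H]1C=C(CO)[C@H](O)[C@H]2OC(C)(C)O[C@@H]12 | intermediate
14 | benzoyl chloride | O=C(Cl)c1ccccc1 | starting material
15 | [(3R,4S,5R,6S)-3-acetoxy-6-hydroxy-4,5-(isopropylidenedioxy)cyclohex-1-en-1-yl]methyl benzoate | CC(=O)O[C@@H]1C=C(COC(=O)c3ccccc3)[C@H](O)[C@H]2OC(C)(C)O[C@@H]12 | intermediate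
16 | [(3R,4R,5R,6S)-3-acetoxy-4,5,6-trihydroxycyclohex-1-en-1-yl]methyl benzoate | CC(=O)O[C@@H]1C=C(COC(=O)c2ccccc2)[C@H](O)[C@@H](O)[C@H]1O | intermediate
17 | 4,5-O-(α-methoxybenzylidene) cyclic orthoester of 16, both epimers at the orthoester carbon (formed in situ) | CC(=O)O[C@@H]1C=C(COC(=O)c3ccccc3)[C@H](O)[C@H]2OC(OC)(c3ccccc3)O[C@@H]12 | intermediate
18 | [(3R,4S,5R,6S)-3-acetoxy-5-(benzoyloxy)-4,6-dihydroxycyclohex-1-en-1-yl]methyl benzoate (CNP0169028.1) | CC(=O)O[C@@H]1C=C(COC(=O)c2ccccc2)[C@H](O)[C@@H](OC(=O)c2ccccc2)[C@H]1O | target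

**Step count and risks**

Total: 10 steps. Longest linear sequence: 10 steps (1 → 18); 4 and 14 are purchased.

The three steps most likely to fail:

Step 2. The strongly acidic boron cation may be tied up by the ester carbonyls of 4 or may degrade this bis(enol acetate). Partial reaction through the exo mode, or incomplete shielding of one enal face, would lower the enantiopurity once C1 is erased. The fallback sets out from 3 and 4 and comes back at 8. The cycloaddition is run thermally without catalyst (toluene, 70 °C, BHT), which should give the endo adduct as a racemate, that is 5 together with the enantiomer of 5 F1. Steps 3 to 5 are then carried out unchanged on the racemate and should give 6, 7 and 8 alongside the enantiomer of 6 F2, the enantiomer of 7 F3 and the enantiomer of 8 F4. The racemic enal is condensed with (1R,2R)-N,N′-dimethyl-1,2-diphenylethane-1,2-diamine (CH2Cl2, 4 Å MS, rt) to two diastereomeric imidazolidines, the aminal of 8 F5 and the aminal of ent-8 F6, which are separated by chromatography. Brief treatment of F5 with aqueous oxalic acid in Et2O should release enantiopure 8 and the recoverable diamine.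

Step 10. The hemiorthoester may collapse without the expected axial preference if both half-chairs are populated, and the benzoyl group may shift between the cis-related O4 and O5 during work-up. The fallback sets out from 15 and comes back at 18, and replaces the stereoelectronic differentiation by a steric one. The C6 hydroxyl is silylated (TBSOTf, 2,6-lutidine, CH2Cl2, −40 °C) to the 6-O-tert-butyldimethylsilyl ether of 15 F7. The acetonide is removed (80 % aq. AcOH, 40 °C) to the 6-O-silyl 4,5-diol F8. The less hindered O4, which is next to the small acetate and not to the silyl ether, is capped (TESCl, imidazole, CH2Cl2, −20 °C) to the 4-O-triethylsilyl 6-O-tert-butyldimethylsilyl ether F9. O5 is then benzoylated with 14 (pyridine, DMAP, rt) to the 5-O-benzoyl bis(silyl ether) F10. HF·pyridine in THF–pyridine removes both silyl groups under acidic conditions that should not move the esters and should give 18.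

Step 5. DBU may go on to remove the γ-hydrogen at C3 of the enal once it is formed, which would start loss of an oxygen substituent and aromatisation, so the window between E2 and over-elimination may be narrow. The fallback sets out from 7 and comes back at 10, and avoids the base-sensitive enal altogether. The aldehyde is reduced (NaBH4, MeOH, −20 °C) to the bromohydrin F11, which is [3,6-diacetoxy-1-bromo-4,5-(isopropylidenedioxy)cyclohexyl]methanol. K2CO3 in MeOH then closes the oxirane by displacement of bromide with inversion at C1 and cleaves both acetates, giving the spiro-epoxide diol F12 (C1–C7 oxirane with its oxygen on the face of O3 and O6). An excess of LiNEt2 (THF, 0 °C → rt) should isomerise the epoxide to the allylic alcohol by syn removal of the C2 hydrogen cis to the epoxide oxygen (H6 is trans to it), which gives triol 10 directly.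

**Further compounds**

F1 | step 2 | enantiomer of 5, (1S,3S,6S)-3,6-diacetoxy-1-bromocyclohex-4-ene-1-carbaldehyde | CC(=O)O[C@H]1C[C@@](Br)(C=O)[C@@H](OC(C)=O)C=C1
F2 | step 2 | enantiomer of 6 | CC(=O)O[C@H]1C[C@@](Br)(C=O)[C@@H](OC(C)=O)[C@H](O)[C@@H]1O
F3 | step 2 | enantiomer of 7 | CC(=O)O[C@H]1C[C@@](Br)(C=O)[C@@H](OC(C)=O)[C@@H]2OC(C)(C)O[C@H]12
F4 | step 2 | enantiomer of 8 | CC(=O)O[C@H]1C=C(C=O)[C@@H](OC(C)=O)[C@@H]2OC(C)(C)O[C@H]12
F5 | step 2 | aminal of 8 with the (1R,2R)-diamine: (4R,5R)-1,3-dimethyl-4,5-diphenylimidazolidin-2-yl group in place of CHO | CC(=O)O[C@@H]1C=C(C3N(C)[C@H](c4ccccc4)[C@@H](c4ccccc4)N3C)[C@H](OC(C)=O)[C@H]2OC(C)(C)O[C@@H]12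
F6 | step 2 | aminal of ent-8 with the (1R,2R)-diamine (diastereomer of F5) | CC(=O)O[C@H]1C=C(C3N(C)[C@H](c4ccccc4)[C@@H](c4ccccc4)N3C)[C@@H](OC(C)=O)[C@@H]2OC(C)(C)O[C@H]12
F7 | step 10 | 6-O-tert-butyldimethylsilyl ether of 15 | CC(=O)O[C@@H]1C=C(COC(=O)c3ccccc3)[C@H](O[Si](C)(C)C(C)(C)C)[C@H]2OC(C)(C)O[C@@H]12
F8 | step 10 | 6-O-tert-butyldimethylsilyl 4,5-diol (F7 without the acetonide) | CC(=O)O[C@@H]1C=C(COC(=O)c2ccccc2)[C@H](O[Si](C)(C)C(C)(C)C)[C@@H](O)[C@H]1O
F9 | step 10 | 4-O-triethylsilyl 6-O-tert-butyldimethylsilyl ether with C5 hydroxyl free | CC(=O)O[C@@H]1C=C(COC(=O)c2ccccc2)[C@H](O[Si](C)(C)C(C)(C)C)[C@@H](O)[C@H]1O[Si](CC)(CC)CC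
F10 | step 10 | 4-O-triethylsilyl 6-O-tert-butyldimethylsilyl ether of 18 | CC(=O)O[C@@H]1C=C(COC(=O)c2ccccc2)[C@H](O[Si](C)(C)C(C)(C)C)[C@@H](OC(=O)c2ccccc2)[C@H]1O[Si](CC)(CC)CC
F11 | step 5 | bromohydrin, [3,6-diacetoxy-1-bromo-4,5-(isopropylidenedioxy)cyclohexyl]methanol, configuration as in 7 | CC(=O)O[C@@H]1C[C@](Br)(CO)[C@H](OC(C)=O)[C@H]2OC(C)(C)O[C@@H]12
F12 | step 5 | spiro-epoxide diol, C1–C7 oxirane with 3,6-diol and 4,5-acetonide | O[C@@H]1C[C@@]2(CO2)[C@H](O)[C@H]3OC(C)(C)O[C@@H]13
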